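**Plan**

- Retrosynthesis: the acid-labile groups are put back first. Ring B is then taken down by two hydrogens to a 3-methyl-2,4-dioxocyclohexane-1-carboxylate and cut at C1'–C6' and C3'–C4'. Next the allylic O–CH2 bond of the resulting 4-aroyloxycrotonate is cut, and last the C1–CO2 and C3–CHO bonds of ring A, back to orcinol.
- Enabling feature: in ring B, C1'(CO2H)–C2'(OH)–C3'(CH3) is a 3-oxopentanoate and C4'(OH)–C5'(H)–C6'(CH2O) is a 4-oxygenated but-2-enoate. The 1,3-dioxygenation makes ring B the dehydro form of a cyclohexane-1,3-dione.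
- Forward: ring A is bought as orcinol; the formyl carbon goes between the two oxygens, and symmetry makes the carboxylation site next to the methyl unambiguous. The carboxylate is joined to methyl 4-bromocrotonate, ring B is built on the crotonate by Michael–Dieckmann annulation, aromatized, and everything is unmasked with acid.
- Stereochemistry: the target has no stereocentre. The three sp3 centres formed in the annulation are uncontrolled and are erased on aromatization.

Key step: step 6

Assumption: anhydrous orcinol is used (the monohydrate is dried azeotropically with toluene).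
Numbering: ring A is C1 (carboxyl-bearing) to C6 (methyl-bearing); ring B is C1' (carboxyl-bearing) to C6' (CH2O-bearing). In the step lines, ArCO = 3-(1,3-dioxolan-2-yl)-2,4-bis(methoxymethoxy)-6-methylbenzoyl; full names are in the compound list.

**Step 1**
Reactants: 1 orcinol (5-methylbenzene-1,3-diol)
Product: 2 1,3-bis(methoxymethoxy)-5-methylbenzene
Conditions: NaH (2.5 equiv), MOMCl (2.4 equiv), DMF, 0 °C → rt
Reagents that add atoms: chloromethyl methyl ether, COCCl
Why: Williamson-type O-alkylation of the bis-phenoxide by the alpha-chloro ether should give the bis-MOM ether, which is base-stable protection and also the directing group for step 2.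

**Step 2**
Reactants: 2 1,3-bis(methoxymethoxy)-5-methylbenzene
Product: 5 2,6-bis(methoxymethoxy)-4-methylbenzaldehyde, via aryllithium 3 (not isolated), via lithium aminoalkoxide 4 (not isolated)
Conditions: n-BuLi (1.2 equiv), TMEDA (1.2 equiv), THF, 0 °C; DMF (2 equiv), 0 °C → rt; H2O
Reagents that add atoms: N,N-dimethylformamide, CN(C)C=O
Why: Directed ortho-metalation, in which the two MOM ethers cooperatively direct lithiation to the carbon between them, followed by formylation of the aryllithium with DMF, should place the future C3 aldehyde carbon without regiochemical ambiguity.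

**Step 3**
Reactants: 5 2,6-bis(methoxymethoxy)-4-methylbenzaldehyde
Product: 6 3-bromo-2,6-bis(methoxymethoxy)-4-methylbenzaldehyde
Conditions: NBS (1.05 equiv), MeCN, 0 °C → rt, dark
Reagents that add atoms: N-bromosuccinimide, O=C1CCC(=O)N1Br
Why: Electrophilic aromatic bromination can give only one monobromide, because the two free ring positions are equivalent by symmetry and each is ortho/para to the MOM ethers and meta to the formyl group, whose deactivation also helps to stop after one bromine.

**Step 4**
Reactants: 6 3-bromo-2,6-bis(methoxymethoxy)-4-methylbenzaldehyde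
Product: 7 2-[3-bromo-2,6-bis(methoxymethoxy)-4-methylphenyl]-1,3-dioxolane
Conditions: TMSOCH2CH2OTMS (1.5 equiv), TMSOTf (5 mol %), CH2Cl2, −78 → −20 °C; pyridine quench
Reagents that add atoms: 1,2-bis(trimethylsilyloxy)ethane, C[Si](C)(C)OCCO[Si](C)(C)C
Why: Noyori acetalization under aprotic conditions at low temperature should convert the hindered, electron-rich aldehyde into its dioxolane without the protic acid and heat that would cut the aryl MOM ethers, giving a protecting-group set that is uniformly base-stable and acid-labile.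

**Step 5**
Reactants: 7 2-[3-bromo-2,6-bis(methoxymethoxy)-4-methylphenyl]-1,3-dioxolane; 8 methyl (E)-4-bromobut-2-enoate
Product: 11 methyl (E)-4-(ArCO-oxy)but-2-enoate, via aryllithium 9 (not isolated), via lithium carboxylate 10 (not isolated)
Conditions: n-BuLi (1.05 equiv), THF, −78 °C; CO2 (dry, excess), −78 °C → rt; evaporate; 8 (1.3 equiv), DMF, rt
Reagents that add atoms: carbon dioxide, O=C=O
Why: Bromine–lithium exchange outruns any deprotonation at −78 °C, carboxylation of the aryllithium gives the lithium benzoate, and SN2 O-alkylation of this carboxylate by the allylic bromide should form the ester without the acid ever being protonated, so the acetal groups never meet acid.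

**Step 6**
Reactants: 11 methyl (E)-4-(ArCO-oxy)but-2-enoate; 12 tert-butyl 3-oxopentanoate
Product: 14 tert-butyl 6-(ArCO-oxymethyl)-3-methyl-2,4-dioxocyclohexane-1-carboxylate (diastereomer/enol mixture), via Michael adduct 13 (not isolated)
Conditions: 12 (1.2 equiv), KOC(CH3)3 (0.2 equiv), THF–t-BuOH (4:1), 0 °C → rt; then KOC(CH3)3 (1.3 equiv), 50 °C; AcOH, 0 °C
Reagents that add atoms: none
Why: The potassium enolate of 12 adds through its doubly activated alpha carbon to the beta carbon of the crotonate in 11 (Michael addition, C1'–C6'); proton exchange with tert-butanol then gives, reversibly, the enolate on the gamma CH2 of the propanoyl group, which attacks the methyl ester carbonyl (Claisen/Dieckmann condensation, C3'–C4') and expels methoxide. The closest known reaction is the Michael–Dieckmann synthesis of dihydroresorcylates (6-alkyl-2,4-dioxocyclohexanecarboxylates) from beta-keto esters and crotonates with one equivalent of alkoxide. Ring B closes in the 6-exo-trig mode, and deprotonation of the new beta-diketone at C3' makes the sequence irreversible and pulls the Michael equilibrium forward. The stereocentres created at C1', C3' and C6' are under no control and need none, since C1' and C3' are epimerizable and all three are erased in step 7. The chemoselectivity required is that enolates and alkoxide attack the crotonate and its methyl ester and not the ring A benzoate, which is shielded by its two ortho substituents (OMOM and CH3), while tert-butoxide is too hindered to transesterify and the tert-butyl ester too hindered to serve as the Claisen acceptor. The aroyloxy group sits gamma to every carbanion formed, so it cannot leave by beta-elimination, and a carboxylate is too poor a leaving group for 3-exo-tet cyclopropane closure.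

**Step 7**
Reactants: 14 tert-butyl 6-(ArCO-oxymethyl)-3-methyl-2,4-dioxocyclohexane-1-carboxylate
Product: 17 tert-butyl 6-(ArCO-oxymethyl)-2,4-dihydroxy-3-methylbenzoate, via bis-silyl diene 15 (not isolated), via bis-silyl arene 16 (not isolated)
Conditions: TMSOTf (2.5 equiv), Et3N (4 equiv), CH2Cl2, 0 °C; pentane, filter, concentrate; DDQ (1.1 equiv), 2,6-lutidine (0.5 equiv), PhH, 0 °C → rt; MeOH, rt
Reagents that add atoms: none
Why: O-silylation of both 1,3-dicarbonyl units under soft enolization should give a 2,4-bis(silyloxy)cyclohexa-1,3-diene that DDQ aromatizes by hydride abstraction from C5' or C6' and loss of a proton (dehydrogenation of a cyclohexadiene, the chemistry of the DDQ oxidation of silyl enol ethers), so that the result does not depend on which diene isomer forms, the C3' methyl cannot trap the oxidant, and the medium stays non-acidic and cannot cleave and decarboxylate the tert-butyl beta-keto ester before it has become an aryl ester; methanol then removes the aryl silyl ethers.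

**Step 8**
Reactants: 17 tert-butyl 6-(ArCO-oxymethyl)-2,4-dihydroxy-3-methylbenzoate
Product: 18 alectorialic acid
Conditions: TFA–CH2Cl2–H2O (10:10:1), anisole (5 equiv), 0 °C → rt
Reagents that add atoms: water, O
Why: Acidolysis with aqueous trifluoroacetic acid should hydrolyse the two MOM ethers and the dioxolane and cleave the tert-butyl ester by alkyl–oxygen fission (loss of isobutene, cation scavenged by anisole), while the hindered benzylic benzoate stays intact because its benzylic carbon is meta to both ring B hydroxyls and is therefore not readily ionized.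

**Compound list**

1 | orcinol (5-methylbenzene-1,3-diol) | Cc1cc(O)cc(O)c1 | starting material
2 | 1,3-bis(methoxymethoxy)-5-methylbenzene | Cc1cc(OCOC)cc(OCOC)c1 | intermediate
3 | [2,6-bis(methoxymethoxy)-4-methylphenyl]lithium | [Li]c1c(OCOC)cc(C)cc1OCOC | intermediate (not isolated)
4 | lithium [2,6-bis(methoxymethoxy)-4-methylphenyl](dimethylamino)methanolate | [Li+].[O-]C(N(C)C)c1c(OCOC)cc(C)cc1OCOC | intermediate (not isolated)
5 | 2,6-bis(methoxymethoxy)-4-methylbenzaldehyde | O=Cc1c(OCOC)cc(C)cc1OCOC | intermediate
6 | 3-bromo-2,6-bis(methoxymethoxy)-4-methylbenzaldehyde | O=Cc1c(OCOC)cc(C)c(Br)c1OCOC | intermediate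
7 | 2-[3-bromo-2,6-bis(methoxymethoxy)-4-methylphenyl]-1,3-dioxolane | Cc1cc(OCOC)c(C2OCCO2)c(OCOC)c1Br | intermediate
8 | methyl (E)-4-bromobut-2-enoate (methyl 4-bromocrotonate) | COC(=O)/C=C/CBr | starting material
9 | [3-(1,3-dioxolan-2-yl)-2,4-bis(methoxymethoxy)-6-methylphenyl]lithium | Cc1cc(OCOC)c(C2OCCO2)c(OCOC)c1[Li] | intermediate (not isolated)
10 | lithium 3-(1,3-dioxolan-2-yl)-2,4-bis(methoxymethoxy)-6-methylbenzoate | Cc1cc(OCOC)c(C2OCCO2)c(OCOC)c1C(=O)[O-].[Li+] | intermediate (not isolated)
11 | methyl (E)-4-{[3-(1,3-dioxolan-2-yl)-2,4-bis(methoxymethoxy)-6-methylbenzoyl]oxy}but-2-enoate | Cc1cc(OCOC)c(C2OCCO2)c(OCOC)c1C(=O)OC/C=C/C(=O)OC | intermediate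
12 | tert-butyl 3-oxopentanoate | CCC(=O)CC(=O)OC(C)(C)C | starting material
13 | 1-tert-butyl 5-methyl 3-({[3-(1,3-dioxolan-2-yl)-2,4-bis(methoxymethoxy)-6-methylbenzoyl]oxy}methyl)-2-propanoylpentanedioate | CCC(=O)C(C(=O)OC(C)(C)C)C(COC(=O)c1c(C)cc(OCOC)c(C2OCCO2)c1OCOC)CC(=O)OC | intermediate (not isolated)
14 | tert-butyl 6-({[3-(1,3-dioxolan-2-yl)-2,4-bis(methoxymethoxy)-6-methylbenzoyl]oxy}methyl)-3-methyl-2,4-dioxocyclohexane-1-carboxylate (diastereomer/enol mixture) | Cc1cc(OCOC)c(C2OCCO2)c(OCOC)c1C(=O)OCC1CC(=O)C(C)C(=O)C1C(=O)OC(C)(C)C | intermediate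
15 | tert-butyl 6-({[3-(1,3-dioxolan-2-yl)-2,4-bis(methoxymethoxy)-6-methylbenzoyl]oxy}methyl)-3-methyl-2,4-bis(trimethylsilyloxy)cyclohexa-1,3-diene-1-carboxylate | Cc1cc(OCOC)c(C2OCCO2)c(OCOC)c1C(=O)OCC1CC(O[Si](C)(C)C)=C(C)C(O[Si](C)(C)C)=C1C(=O)OC(C)(C)C | intermediate (not isolated)
16 | tert-butyl 6-({[3-(1,3-dioxolan-2-yl)-2,4-bis(methoxymethoxy)-6-methylbenzoyl]oxy}methyl)-3-methyl-2,4-bis(trimethylsilyloxy)benzoate | Cc1cc(OCOC)c(C2OCCO2)c(OCOC)c1C(=O)OCc1cc(O[Si](C)(C)C)c(C)c(O[Si](C)(C)C)c1C(=O)OC(C)(C)C | intermediate (not isolated)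
17 | tert-butyl 6-({[3-(1,3-dioxolan-2-yl)-2,4-bis(methoxymethoxy)-6-methylbenzoyl]oxy}methyl)-2,4-dihydroxy-3-methylbenzoate | Cc1cc(OCOC)c(C2OCCO2)c(OCOC)c1C(=O)OCc1cc(O)c(C)c(O)c1C(=O)OC(C)(C)C | intermediate
18 | alectorialic acid, 6-{[(3-formyl-2,4-dihydroxy-6-methylbenzoyl)oxy]methyl}-2,4-dihydroxy-3-methylbenzoic acid | Cc1cc(O)c(C=O)c(O)c1C(=O)OCc1cc(O)c(C)c(O)c1C(=O)O | target

**Step count**

Total: 8 steps. Longest linear sequence: 8 steps (1 → 18); compounds 8 and 12 are purchased and enter at steps 5 and 6.

**Steps most likely to fail**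

Step 6. The aroyloxycrotonate may not survive the alkoxide: gamma-deprotonation may deconjugate it, the acyl group may move from oxygen to a neighbouring carbanion, or a cyclopropane may close with loss of the aroate. The Claisen closure may also be outrun by retro-Michael cleavage. In that case the C6' oxygen would be carried as a silyl ether and ring A attached only after ring B is aromatic. The fallback sets out from 12 (and from 10 for the acid partner) and comes back at 17. Annulation under the step 6 conditions with methyl (E)-4-(tert-butyldimethylsilyloxy)but-2-enoate F1 (Wittig reaction of commercial (tert-butyldimethylsilyloxy)acetaldehyde with methyl (triphenylphosphoranylidene)acetate) should pass through the Michael adduct 1-tert-butyl 5-methyl 3-[(tert-butyldimethylsilyloxy)methyl]-2-propanoylpentanedioate F2 to tert-butyl 6-[(tert-butyldimethylsilyloxy)methyl]-3-methyl-2,4-dioxocyclohexane-1-carboxylate F3. Aromatization as in step 7, through the bis(trimethylsilyloxy)diene F4 and the bis(trimethylsilyloxy)arene F5, should give tert-butyl 6-[(tert-butyldimethylsilyloxy)methyl]-2,4-dihydroxy-3-methylbenzoate F6. HF·pyridine in THF at 0 °C would free tert-butyl 2,4-dihydroxy-6-(hydroxymethyl)-3-methylbenzoate F7. The lithium carboxylate 10 would be protonated with cold aqueous KHSO4 (pH 4) to 3-(1,3-dioxolan-2-yl)-2,4-bis(methoxymethoxy)-6-methylbenzoic acid F8. Mitsunobu esterification of F7 with F8 (PPh3, DIAD, THF, 0 °C, kept cold against lactonization) would then give 17; the carboxylic acid is by far the most acidic pronucleophile.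

Step 7. Silylation may stop at the mono-silylated vinylogous ester, or DDQ may add to a diene carbon instead of abstracting hydride. The unsaturation would then be introduced by selenoxide elimination at C1'. The fallback sets out from 14 and comes back at 17. LiN(SiMe3)2 (2.2 equiv) in THF at −78 °C should deprotonate C3'–H and then C1'–H. PhSeBr should react at the more basic C1' carbanion to give tert-butyl 6-(ArCO-oxymethyl)-3-methyl-2,4-dioxo-1-(phenylselanyl)cyclohexane-1-carboxylate F9. H2O2/pyridine in CH2Cl2 at 0 °C would oxidize it to the selenoxide F10, whose syn-elimination can only take the C6' hydrogen. The resulting C1'=C6' enedione tautomerizes to 17.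

Step 8. The strong acid needed for the tert-butyl ester may cause loss of CO2 from the freed beta-resorcylic acid, lactonization of ring B onto its benzylic carbon with expulsion of the ring A acid, or C-alkylation of the resorcinol rings by tert-butyl or formaldehyde-derived cations. The unmasking would then be split into two mechanistically different operations. The fallback sets out from 17 and comes back at 18. HCl (1 M) in THF–MeOH at rt to 40 °C should remove only the MOM groups and the dioxolane, giving tert-butyl 6-{[(3-formyl-2,4-dihydroxy-6-methylbenzoyl)oxy]methyl}-2,4-dihydroxy-3-methylbenzoate F11. TMSOTf/2,6-lutidine in CH2Cl2 at 0 °C would convert the tert-butyl ester into a silyl ester with loss of isobutene under buffered aprotic conditions, giving the persilylated trimethylsilyl ester F12. Methanolysis at rt would release 18.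

**Further compounds**

F1 | step 6 | methyl (E)-4-(tert-butyldimethylsilyloxy)but-2-enoate | COC(=O)/C=C/CO[Si](C)(C)C(C)(C)C
F2 | step 6 | 1-tert-butyl 5-methyl 3-[(tert-butyldimethylsilyloxy)methyl]-2-propanoylpentanedioate | CCC(=O)C(C(=O)OC(C)(C)C)C(CO[Si](C)(C)C(C)(C)C)CC(=O)OC
F3 | step 6 | tert-butyl 6-[(tert-butyldimethylsilyloxy)methyl]-3-methyl-2,4-dioxocyclohexane-1-carboxylate | CC1C(=O)CC(CO[Si](C)(C)C(C)(C)C)C(C(=O)OC(C)(C)C)C1=O
F4 | step 6 | tert-butyl 6-[(tert-butyldimethylsilyloxy)methyl]-3-methyl-2,4-bis(trimethylsilyloxy)cyclohexa-1,3-diene-1-carboxylate | CC1=C(O[Si](C)(C)C)CC(CO[Si](C)(C)C(C)(C)C)C(C(=O)OC(C)(C)C)=C1O[Si](C)(C)C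
F5 | step 6 | tert-butyl 6-[(tert-butyldimethylsilyloxy)methyl]-3-methyl-2,4-bis(trimethylsilyloxy)benzoate | Cc1c(O[Si](C)(C)C)cc(CO[Si](C)(C)C(C)(C)C)c(C(=O)OC(C)(C)C)c1O[Si](C)(C)C
F6 | step 6 | tert-butyl 6-[(tert-butyldimethylsilyloxy)methyl]-2,4-dihydroxy-3-methylbenzoate | Cc1c(O)cc(CO[Si](C)(C)C(C)(C)C)c(C(=O)OC(C)(C)C)c1O
F7 | step 6 | tert-butyl 2,4-dihydroxy-6-(hydroxymethyl)-3-methylbenzoate | Cc1c(O)cc(CO)c(C(=O)OC(C)(C)C)c1O
F8 | step 6 | 3-(1,3-dioxolan-2-yl)-2,4-bis(methoxymethoxy)-6-methylbenzoic acid | Cc1cc(OCOC)c(C2OCCO2)c(OCOC)c1C(=O)O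
F9 | step 7 | tert-butyl 6-({[3-(1,3-dioxolan-2-yl)-2,4-bis(methoxymethoxy)-6-methylbenzoyl]oxy}methyl)-3-methyl-2,4-dioxo-1-(phenylselanyl)cyclohexane-1-carboxylate | Cc1cc(OCOC)c(C2OCCO2)c(OCOC)c1C(=O)OCC1CC(=O)C(C)C(=O)C1([Se]c1ccccc1)C(=O)OC(C)(C)C
F10 | step 7 | tert-butyl 6-({[3-(1,3-dioxolan-2-yl)-2,4-bis(methoxymethoxy)-6-methylbenzoyl]oxy}methyl)-3-methyl-2,4-dioxo-1-(phenylseleninyl)cyclohexane-1-carboxylate | Cc1cc(OCOC)c(C2OCCO2)c(OCOC)c1C(=O)OCC1CC(=O)C(C)C(=O)C1([Se](=O)c1ccccc1)C(=O)OC(C)(C)C
F11 | step 8 | tert-butyl 6-{[(3-formyl-2,4-dihydroxy-6-methylbenzoyl)oxy]methyl}-2,4-dihydroxy-3-methylbenzoate | Cc1cc(O)c(C=O)c(O)c1C(=O)OCc1cc(O)c(C)c(O)c1C(=O)OC(C)(C)C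
F12 | step 8 | trimethylsilyl 6-({[3-formyl-6-methyl-2,4-bis(trimethylsilyloxy)benzoyl]oxy}methyl)-3-methyl-2,4-bis(trimethylsilyloxy)benzoate | Cc1cc(O[Si](C)(C)C)c(C=O)c(O[Si](C)(C)C)c1C(=O)OCc1cc(O[Si](C)(C)C)c(C)c(O[Si](C)(C)C)c1C(=O)O[Si](C)(C)C
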